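The meeting asked how much links stands after 3.0 h in the flasks ochre to green, which differ in their charge of first end groups while the second end groups go in as equal portions.

| flask | first end groups | second end groups | remark | time |
|---|---|---|---|---|
| larch | 0.12 M | 0.40 M (in portions, 2) | run made earlier; portions every 80 min |  |
| elm | 0.42 M | 0.40 M (in portions, 2) | run made earlier; portions every 80 min |  |
| cedar | 1.4 M | 0.40 M (in portions, 2) | run made earlier; portions every 80 min |  |
| ochre | 0.10 M | 0.400 M (in portions, 2) | the portions of second end groups follow each other after 80 min, the first at the start | 3.0 h |
| violet | 0.20 M | 0.400 M (in portions, 2) | the portions of second end groups follow each other after 80 min, the first at the start | 3.0 h |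
| teal | 0.40 M | 0.400 M (in portions, 2) | the portions of second end groups follow each other after 80 min, the first at the start | 3.0 h |
| blue | 0.80 M | 0.400 M (in portions, 2) | the portions of second end groups follow each other after 80 min, the first at the start | 3.0 h |
| green | 1.5 M | 0.400 M (in portions, 2) | the portions of second end groups follow each other after 80 min, the first at the start | 3.0 h |

| run | time / min | links / % | first end groups / % |
|---|---|---|---|
| larch | 20.0 | 17.7 | 59.7 |
| larch | 40.0 | 19.9 | 36.0 |
| larch | 50.0 | 22.6 | 29.4 |
| larch | 80.0 | 20.9 | 14.7 |
| larch | 90.0 | 21.5 | 11.7 |
| elm | 20.0 | 9.3 | 65.3 |
| elm | 40.0 | 10.5 | 52.8 |
| elm | 50.0 | 9.7 | 53.3 |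
| elm | 80.0 | 7.6 | 52.7 |
| elm | 90.0 | 13.3 | 39.6 |
| cedar | 8.00 | 2.8 | 87.4 |
| cedar | 15.0 | 4.6 | 85.9 |
| cedar | 25.0 | 3.6 | 86.7 |
| cedar | 50.0 | 1.2 | 85.5 |
| cedar | 90.0 | 6.3 | 72.5 |

(standard deviation of a reading: 1 percentage point)

- "hardly changes" means that all values lie within two and a half points (for a concentration: within two and a half percent of the largest)

- [links] at the end for ochre, violet, teal, blue, green, in this order
- how the row runs (hardly changes / rises, then falls / rises all the way / falls, then rises / falls all the way)

The first speaker proposed to follow the fraction of first end groups left and not the links made. She pointed to the elm run, where that fraction read 52.8% at 40.0 min and 52.7% at 80.0 min, and to the cedar run, where it read 85.9% at 15.0 min and 85.5% at 50.0 min. She reported that one first end group taken per second end group added gives 52.4% for elm and 85.7% for cedar after the first portion, so the readings stood where that portion put them. For blue she reckoned 50.0% once both portions are used up and for green 73.3%. She called this the floor: one minus the second end groups added over the first end groups charged, where second end groups are the limiting reagent.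

The second speaker objected that links are asked, not what is left. He read links over the fraction gone at 90.0 min and found 0.243 for larch, 0.220 for elm and 0.229 for cedar, which lie close together. The first speaker answered that the fraction gone times the charge is 0.400 M for blue and 0.400 M for green, so at a common share their links should be equal. The meeting committed to a row that climbs towards equal charges and then runs level. It left the height open, since the last cedar reading stands at 90.0 min, earlier than the 3.0 h to which the flasks run.

The forecast gave 0.022 M, 0.045 M, 0.06 M, 0.04 M and 0.015 M, rises, then falls, falling at the end where the meeting's row stays level, on the ground that “high charges lose links during the long tail”.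

The simulation gave 0.0211 M, 0.0355 M, 0.0577 M, 0.0561 M and 0.0558 M, rises, then falls.

    first end groups + second end groups → rings, rate k1*[first end groups] as long as [second end groups] is above zero (k = 0.0150 min⁻¹)
    links ⇌ isomer of the product (K = 1.20, k = 0.0140 min⁻¹)
    first end groups + second end groups → links (k = 0.0690 M⁻¹ min⁻¹)

Blue ended with 50% of its first end groups left against a floor of 50.0%, and green with 73% against 73.3%, while their links stood at 0.0561 M and 0.0558 M. In ochre, the half-life of links by the forward step to isomer of the product alone, 0.83 h, is shorter than the run time of 3.0 h. At 3.00 h ochre makes links more slowly than it uses them up, each step taken net, the ratio of the two rates being 0.261.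

(Readings and results stem from a simulated flask with constants of no real substance; noise was put on by code.)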